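**Plan**
1. The target is read as the cis-(3S,4S)-3,4-diol of a 2,2-dimethylchroman (ring A = benzene ring; pyran ring = O1–C2–C3–C4–C4a–C8a) with OMe on C5 and an (E)-4-hydroxycinnamoyl group on C8.
2. Retrosynthetic cuts, in order: enone Cα=Cβ (to the 8-acetyl diol and 4-hydroxybenzaldehyde); C8–acetyl (to C8–Br); C4 carbinol (to the C4 ketone); O1–C8a together with C2–C3 (to acetone and an ortho-fluoroaryl benzyloxymethyl ketone); C4–C4a (to lithiated 4-bromo-3-fluoroanisole and an N-methoxy-N-methylamide).
3. Enabling feature: C2 with its two methyl groups and O1 is the C=O of acetone. C4 is benzylic on ring A and ortho to C8a, so as a ketone it makes C3–H acidic and a C8a–F bond open to substitution. The unit C8a–C4a–C4–C3 then has a nucleophilic end (C3) and an electrophilic end (C8a) that match the two ends of the acetone carbonyl.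
4. Forward: ring A is bought; the C4–C3 chain is placed between F and OMe by ortho-lithiation; the pyranone ring closes in the annulation with acetone; then ketone reduction, acetyl for bromine, debenzylation and chalcone formation.
5. Stereochemistry: C3 and C4 are both set in one catalytic step, an asymmetric transfer hydrogenation of the racemic 3-benzyloxychroman-4-one under dynamic kinetic resolution (catalyst sets C4, hydride anti to OBn gives cis). The E alkene is the thermodynamic outcome of the condensation.

Key step: step 2

Remark: 2-(benzyloxy)-N-methoxy-N-methylacetamide (2) is taken as a catalogue compound.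

**Route**

Step 1
Reactants: 1 4-bromo-3-fluoroanisole; 2 2-(benzyloxy)-N-methoxy-N-methylacetamide
Product: 4 2-(benzyloxy)-1-(3-bromo-2-fluoro-6-methoxyphenyl)ethan-1-one, via aryllithium 3 (not isolated)
Conditions: LiN(i-Pr)2, THF, -78 °C; then 2, -78 °C; 1 M HCl quench
Reagents that add atoms: none
Why: Directed ortho-metalation should remove the most acidic ring proton, the one flanked by F and OMe (an amide base avoids Br/Li exchange, and -78 °C avoids loss of LiF), and acylation of the aryllithium by the N-methoxy-N-methylamide stops at the ketone (Weinreb ketone synthesis); no stereocentre is formed.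

Step 2
Reactants: 4 2-(benzyloxy)-1-(3-bromo-2-fluoro-6-methoxyphenyl)ethan-1-one; 5 acetone
Product: 8 rac-3-(benzyloxy)-8-bromo-5-methoxy-2,2-dimethylchroman-4-one, via lithium enolate 6 (not isolated), via lithium aldolate 7 (not isolated)
Conditions: LiN(SiMe3)2, THF, -78 °C; acetone (5 equiv), -78 °C; then DMPU, -78 to 40 °C
Reagents that add atoms: none
Why: Proposed new method: LiN(SiMe3)2 should give the chelated Z-enolate 6, whose C3 adds to the carbonyl carbon of acetone (aldol addition, C2–C3 bond) to give the tertiary alkoxide 7, and this alkoxide should then attack the fluorine-bearing carbon C8a ortho to the C4 ketone and expel fluoride (addition–elimination SNAr, O1–C8a bond), so that the step is a stepwise anionic [4+2] annulation of the unit C8a–C4a–C4–C3 with the C=O of acetone. The closest known reaction types are tandem carbonyl-addition/SNAr annulations of ortho-fluoroaryl ketone enolates with imines (to dihydroquinolin-4-ones) and the two-step aldol addition then base-mediated SNAr closure to chroman-4-ones; the untested part is a simple ketone acceptor in one flask, which rests on the reversible aldol being drained by the irreversible C–F substitution. The pyranone ring closes by 6-exo-trig attack of the alkoxide oxygen on the aromatic carbon C8a. The new stereocentre C3 is formed without control on purpose, because it lies alpha to the ketone and is corrected in step 3. The step needs substitution at C–F and not at C–Br or C–OMe, and enolisation at C3 only: fluoride is the only good SNAr leaving group ortho to the carbonyl, the bromide is meta to it, and ring A carries no second enolisable acyl group because C8 holds bromine in place of the later acetyl group.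

Step 3
Reactants: 8 rac-3-(benzyloxy)-8-bromo-5-methoxy-2,2-dimethylchroman-4-one
Product: 9 (3S,4S)-3-(benzyloxy)-8-bromo-5-methoxy-2,2-dimethylchroman-4-ol
Conditions: RuCl[(R,R)-TsDPEN](p-cymene) (2 mol %), HCO2H/Et3N (5:2), DMF, 40 °C
Reagents that add atoms: none
Why: Noyori–Ikariya asymmetric transfer hydrogenation under dynamic kinetic resolution: the C3 epimers of 8 should interconvert by base-mediated enolisation faster than they are reduced, the (R,R) catalyst should deliver hydride to the C4 face that gives the 4S carbinol (aryl ketone model, CH–π contact of ring A with the p-cymene ligand), and hydride should enter anti to the C3 benzyloxy group, so only one enantiomer of the ketone is reduced quickly and the cis-(3S,4S) alcohol should result.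

Step 4
Reactants: 9 (3S,4S)-3-(benzyloxy)-8-bromo-5-methoxy-2,2-dimethylchroman-4-ol
Product: 11 1-[(3S,4S)-3-(benzyloxy)-4-hydroxy-5-methoxy-2,2-dimethylchroman-8-yl]ethan-1-one, via enol ether 10 (not isolated)
Conditions: tributyl(1-ethoxyvinyl)stannane, Pd(PPh3)4 (5 mol %), toluene, 100 °C; then 1 M HCl, THF, 0 °C, brief
Reagents that add atoms: tributyl(1-ethoxyvinyl)stannane CCCC[Sn](CCCC)(CCCC)C(=C)OCC; water O
Why: Stille coupling of the aryl bromide (oxidative addition to zerovalent palladium, transmetalation, reductive elimination) tolerates the free alcohol, and the aryl enol ether 10 hydrolyses to the methyl ketone in cold dilute acid far faster than the C4 carbinol can ionise, so both stereocentres should be kept.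

Step 5
Reactants: 11 1-[(3S,4S)-3-(benzyloxy)-4-hydroxy-5-methoxy-2,2-dimethylchroman-8-yl]ethan-1-one
Product: 12 1-[(3S,4S)-3,4-dihydroxy-5-methoxy-2,2-dimethylchroman-8-yl]ethan-1-one
Conditions: H2 (1 atm), 10% Pd/C, EtOAc, rt
Reagents that add atoms: none
Why: Hydrogenolysis of the benzyl ether in a neutral aprotic solvent at 1 atm should be faster than reduction of the hindered ortho-alkoxy aryl ketone or cleavage of the secondary benzylic C4–OH, and no halogen or alkene is present at this stage.

Step 6
Reactants: 12 1-[(3S,4S)-3,4-dihydroxy-5-methoxy-2,2-dimethylchroman-8-yl]ethan-1-one; 13 4-hydroxybenzaldehyde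
Product: 14 (E)-1-[(3S,4S)-3,4-dihydroxy-5-methoxy-2,2-dimethylchroman-8-yl]-3-(4-hydroxyphenyl)prop-2-en-1-one
Conditions: KOH (50% aq), EtOH, rt; then AcOH to pH 6
Reagents that add atoms: none
Why: Claisen–Schmidt condensation (aldol addition of the methyl ketone enolate to the aldehyde, then E1cB loss of water) should give the conjugated E enone as the thermodynamic product, and C3 and C4 are not alpha to a carbonyl group and should be stable to base.

**Compound list**
1 | 4-bromo-3-fluoroanisole (1-bromo-2-fluoro-4-methoxybenzene) | COc1ccc(Br)c(F)c1 | starting material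
2 | 2-(benzyloxy)-N-methoxy-N-methylacetamide | CON(C)C(=O)COCc1ccccc1 | starting material
3 | (3-bromo-2-fluoro-6-methoxyphenyl)lithium | COc1ccc(Br)c(F)c1[Li] | intermediate
4 | 2-(benzyloxy)-1-(3-bromo-2-fluoro-6-methoxyphenyl)ethan-1-one | COc1ccc(Br)c(F)c1C(=O)COCc1ccccc1 | intermediate
5 | acetone | CC(C)=O | starting material
6 | lithium (Z)-2-(benzyloxy)-1-(3-bromo-2-fluoro-6-methoxyphenyl)ethen-1-olate | COc1ccc(Br)c(F)c1/C([O-])=C/OCc1ccccc1.[Li+] | intermediate
7 | lithium 3-(benzyloxy)-4-(3-bromo-2-fluoro-6-methoxyphenyl)-2-methyl-4-oxobutan-2-olate (racemic) | COc1ccc(Br)c(F)c1C(=O)C(OCc1ccccc1)C(C)(C)[O-].[Li+] | intermediate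
8 | rac-3-(benzyloxy)-8-bromo-5-methoxy-2,2-dimethylchroman-4-one | COc1ccc(Br)c2c1C(=O)C(OCc1ccccc1)C(C)(C)O2 | intermediate
9 | (3S,4S)-3-(benzyloxy)-8-bromo-5-methoxy-2,2-dimethylchroman-4-ol | COc1ccc(Br)c2c1[C@H](O)[C@H](OCc1ccccc1)C(C)(C)O2 | intermediate
10 | (3S,4S)-3-(benzyloxy)-8-(1-ethoxyvinyl)-5-methoxy-2,2-dimethylchroman-4-ol | COc1ccc(C(=C)OCC)c2c1[C@H](O)[C@H](OCc1ccccc1)C(C)(C)O2 | intermediate
11 | 1-[(3S,4S)-3-(benzyloxy)-4-hydroxy-5-methoxy-2,2-dimethylchroman-8-yl]ethan-1-one | COc1ccc(C(C)=O)c2c1[C@H](O)[C@H](OCc1ccccc1)C(C)(C)O2 | intermediate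
12 | 1-[(3S,4S)-3,4-dihydroxy-5-methoxy-2,2-dimethylchroman-8-yl]ethan-1-one | COc1ccc(C(C)=O)c2c1[C@H](O)[C@H](O)C(C)(C)O2 | intermediate
13 | 4-hydroxybenzaldehyde | O=Cc1ccc(O)cc1 | starting material
14 | (E)-1-[(3S,4S)-3,4-dihydroxy-5-methoxy-2,2-dimethylchroman-8-yl]-3-(4-hydroxyphenyl)prop-2-en-1-one | COc1ccc(C(=O)/C=C/c2ccc(O)cc2)c2c1[C@H](O)[C@H](O)C(C)(C)O2 | target

**Step count**
Total steps: 6. Longest linear sequence: 6 steps (from 1).

**Steps most likely to fail**

Step 2 (proposed new method). The aldolate may revert to enolate and acetone faster than it closes onto C8a, it may lose water to the enone, and acetone may be used up by self-condensation. The fallback uses known chemistry and closes the ring at O1–C2 in place of O1–C8a. It sets out from 4, which is heated with KOH in DMSO/H2O at 70 °C (SNAr of the ortho-acyl fluoride by hydroxide) to give 2-(benzyloxy)-1-(3-bromo-2-hydroxy-6-methoxyphenyl)ethan-1-one F1. F1 is then condensed with acetone 5 and pyrrolidine in MeOH at 60 °C (Kabbe condensation: aldol-type condensation through the enamine/iminium pair, then 6-endo oxa-Michael addition of the phenol). The sequence comes back to the route at 8.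

Step 3. Interconversion of the C3 epimers may be too slow under the reduction conditions, so that the resolution is not dynamic, or facial discrimination may be poor, with erosion of cis selectivity or enantiopurity. The fallback replaces catalyst control by substrate control and a separation. It sets out from 8, which is reduced with LiBH(s-Bu)3 in THF at -78 °C (hydride anti to the benzyloxy group) to racemic cis-3-(benzyloxy)-8-bromo-5-methoxy-2,2-dimethylchroman-4-ol F2. The enantiomers of F2 are separated by preparative chromatography on a chiral stationary phase. The (3S,4S) enantiomer is 9, where the route is rejoined, and (3R,4R)-3-(benzyloxy)-8-bromo-5-methoxy-2,2-dimethylchroman-4-ol F3 is set aside.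

Step 6. The aldehyde may be deactivated as its phenoxide so that the condensation stalls, with slow loss of material in strong base. The fallback masks the phenol and unmasks it under neutral conditions. It sets out from 12, which is condensed with 4-(allyloxy)benzaldehyde (Ba(OH)2·8H2O, MeOH, 40 °C) to give (E)-3-[4-(allyloxy)phenyl]-1-[(3S,4S)-3,4-dihydroxy-5-methoxy-2,2-dimethylchroman-8-yl]prop-2-en-1-one F4. The allyl group of F4 is then transferred to N-methylaniline with Pd(PPh3)4 in THF at rt (through a π-allyl complex of palladium), which gives 14.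

**Further compounds**
F1 | step 2 | 2-(benzyloxy)-1-(3-bromo-2-hydroxy-6-methoxyphenyl)ethan-1-one | COc1ccc(Br)c(O)c1C(=O)COCc1ccccc1
F2 | step 3 | racemic cis-3-(benzyloxy)-8-bromo-5-methoxy-2,2-dimethylchroman-4-ol | COc1ccc(Br)c2c1[C@H](O)[C@H](OCc1ccccc1)C(C)(C)O2.COc1ccc(Br)c2c1[C@@H](O)[C@@H](OCc1ccccc1)C(C)(C)O2
F3 | step 3 | (3R,4R)-3-(benzyloxy)-8-bromo-5-methoxy-2,2-dimethylchroman-4-ol | COc1ccc(Br)c2c1[C@@H](O)[C@@H](OCc1ccccc1)C(C)(C)O2
F4 | step 6 | (E)-3-[4-(allyloxy)phenyl]-1-[(3S,4S)-3,4-dihydroxy-5-methoxy-2,2-dimethylchroman-8-yl]prop-2-en-1-one | COc1ccc(C(=O)/C=C/c2ccc(OCC=C)cc2)c2c1[C@H](O)[C@H](O)C(C)(C)O2
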